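Compound numbers 1–11 are those of the steps below; isochromene numbering is used for 7, 8 and 11, benzoate numbering for 1–6.

## The problem

Target 11 is a C27 meroterpenoid in which a 2-pyranone (ring A: O2, C1, C8a, C4a, C4, C3) is fused through C4a–C8a to a six-membered carbocycle (ring B: C4a, C5, C6, C7, C8, C8a). Ring B carries a C6 ketone, a C7 methyl group and a C8 enol that is hydrogen-bonded to the C1 lactone carbonyl. Ring B is not an arene but the C5-alkylated keto tautomer of a resorcinol. Its only stereocenter, C5, is quaternary (CH3, farnesyl C1′, C6, C4a) and has the (S) configuration; nothing can relay to it or correct it by epimerization, so its absolute sense must come from a reagent or catalyst. C5 competes with three other nucleophilic sites of the same π system (C7, O6, O8), and the product is a vinylogous acid that is itself nucleophilic at C7 and oxygen, so over-alkylation is a built-in danger. The (2E,6E)-farnesyl chain holds three trisubstituted alkenes next to a cross-conjugated dienone that readily terminates cation–olefin cyclization, so strong Brønsted or Lewis acids and electrophilic oxidants are excluded once the chain is attached. The enol lactone of ring A opens with hard nucleophiles, so harsh basic end-game conditions are equally unwelcome.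

The feature that makes the key step possible: C5 is ortho to O6 and bonded to the ring-fusion carbon C4a. The 6-hydroxyisochromenone is therefore an oxygen analogue of a 1,3-disubstituted 2-naphthol, with ring A in the place of the benzo ring, C5 in the place of naphthol C1 and the C7 methyl in the place of the 3-substituent. Attack at C5 leaves the O2–C3=C4–C4a=C8a–C1 pyranone conjugation and the O8–H···O=C1 hydrogen bond intact, whereas attack at C7 destroys both.

## Retrosynthesis

**11 ⇒ 8 + 10 (C5–C1′ bond).** This cut removes fifteen carbons, the only stereocenter and the whole acid-sensitive triene in one operation, and it follows the presumed biosynthesis (C-prenylation of the aromatic polyketide). The precursor 8, 6,8-dihydroxy-3,5,7-trimethyl-1H-isochromen-1-one, is flat and achiral. The neighbouring cut, C5–CH3, would carry the farnesyl chain through the Lewis-acid steps of arene synthesis. Ring-forming cuts would leave the quaternary centre to be made in an acyclic or monocyclic setting without the bias described above. The forward reaction must deliver C5 over C7 and oxygen, the primary over the tertiary allyl terminus, retention of the 2′E geometry, mono-alkylation, and one face of a planar nucleophile. An η3-farnesyl complex of zerovalent palladium bearing a chiral diphosphine, generated from tert-butyl farnesyl carbonate 10, is chosen as the electrophile. It makes O-alkylation reversible and places the stereo-determining event in a chiral pocket.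

**10 ⇒ 9 (O–C(=O) bond).** Stereodefined (2E,6E)-farnesol 9 is commercial. The tert-butyl carbonate is the leaving group that releases its own base on ionization and adds only one step on a side branch.

**8 ⇒ 7 ⇒ 6 (two O–CH3 bonds; C1–O2 bond of ring A).** Ring A is not the difficulty of this target, so it is closed conventionally at oxygen. Keto ester 6, methyl 2,4-dimethoxy-3,5-dimethyl-6-(2-oxopropyl)benzoate, lactonizes through its enol to 6,8-dimethoxy-3,5,7-trimethyl-1H-isochromen-1-one 7. The two methyl ethers, needed only for the carbanion chemistry before, are then cleaved. The sequence must avoid the hot protic acid under which free resorcylic acids decarboxylate, hence lactone first, ether cleavage second.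

**6 ⇒ 4 + 5 (C4–C3 bond).** The acetonyl side chain is made by acylating the benzylic anion of methyl 2,4-dimethoxy-3,5,6-trimethylbenzoate 4 with N-methoxy-N-methylacetamide 5. Of the three aryl methyl groups of 4, only the one ortho to the ester is conjugated with it, so the site of deprotonation is fixed by structure. The amide must stop at the ketone stage.

**4 ⇒ 3 ⇒ 2 ⇒ 1 (two O–CH3 bonds; C5–CH3 bond).** Methyl 2,4-dihydroxy-3,6-dimethylbenzoate 1 is a bulk fragrance chemical that already holds four of the six ring substituents and has a single free ring position. Formylation there gives 2, deoxygenation gives the trimethyl ester 3, and O-methylation gives 4. No regiochemical question arises in any of the three steps.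

## Roads not taken

**Alternative 1:** The most obvious route makes the same C5–C1′ cut but closes it as an SN2 alkylation of the dilithium salt of 8 with farnesyl bromide, giving racemate A1, followed by resolution. It is the closest to known dearomative prenylations of orsellinate-type arenes. However, it has no element of absolute control, so half of the most valuable intermediate is discarded at the last stage. O-alkylation by the bromide is irreversible, and a resolution step is added. The chosen plan uses the same precursor and the same number of steps to 11 without the loss. Alternative 1 is kept as the fallback.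

**Alternative 2:** The same bond is formed by a sigmatropic relay from O8. The 8-O-farnesyl ether A2 would undergo a [3,3] Claisen shift to C7, giving the ortho-dienone A3, and then a [3,3] Cope shift to C5 (para-Claisen rearrangement), leaving O6 free to tautomerize to 11. This solves C5 against C7 by geometry, but it is worse on three counts:
- A2 requires alkylation of the less acidic, chelated O8, which means masking and unmasking O6 (two to three more steps).
- The chain passes twice through a chair transition state at the tertiary carbon C3′, where CH3 and CH2R compete for the pseudo-equatorial site, so the 2′E geometry is eroded.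
- The rearrangement is achiral unless a stoichiometric chiral Lewis acid is bound to a substrate that offers it several competing basic sites.

**Alternative 3:** Ring A is made last by closure at carbon (C4–C4a bond). The monocyclic benzoate A4 would be dearomatized by C-farnesylation and hydrolyzed to the dienone acid A5. The pyranone would then be annulated by oxidative C–H activation of the acid's β-vinylic C–H with a propyne equivalent, using a trivalent rhodium catalyst such as [Cp*RhCl2]2 with Cu(OAc)2. This is worse for the following reasons:
- A4 lacks the naphthol-like bias: both of its methyl-bearing ring carbons are dearomatizing sites of similar standing, and the one between the two oxygens is the more electron-rich.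
- Terminal alkynes are poor partners in such annulations, and the regiochemistry of a surrogate is a second selectivity problem.
- The oxidant and the electrophilic metal would meet the triene and the chelating vinylogous acid.
- A5 is a vinylogous β-keto acid liable to decarboxylation.
- Two to three steps follow the stereo-defining event instead of none.

Key step: step 7

Assumption: the sense of induction of the chiral diphosphine on this nucleophile cannot be assigned from a model with confidence. The route is written with the (R,R) ligand; the equally available (S,S) ligand is to be used instead if the first run delivers the (5R) antipode.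

## Route

Step 1
Reactants: 1 methyl 2,4-dihydroxy-3,6-dimethylbenzoate
Product: 2 methyl 5-formyl-2,4-dihydroxy-3,6-dimethylbenzoate
Conditions: Cl2CHOMe (1.5 equiv), TiCl4 (2.5 equiv), CH2Cl2, 0 °C to rt; then 1 M HCl, 0 °C
Reagents that add atoms: dichloromethyl methyl ether, COC(Cl)Cl (formyl carbon); water, O (carbonyl oxygen on hydrolysis)
Why: Rieche formylation (electrophilic aromatic substitution by the TiCl4-activated dichloromethyl ether); C5 is the only unsubstituted ring carbon of 1 and is ortho/para to the two titanium-bound phenoxides, so no regiochemical choice arises, and the aryl(chloro)methyl ether is hydrolyzed to the aldehyde on work-up.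

Step 2
Reactants: 2 methyl 5-formyl-2,4-dihydroxy-3,6-dimethylbenzoate
Product: 3 methyl 2,4-dihydroxy-3,5,6-trimethylbenzoate
Conditions: H2 (3 atm), 10% Pd/C, AcOH, cat. HCl, rt
Reagents that add atoms: none
Why: Hydrogenolysis of an ortho/para-hydroxybenzaldehyde to the cresol over Pd/C in acid, through the benzylic alcohol whose C–O bond is activated by the two ring hydroxyls; ester and ring should be untouched under these mild conditions.

Step 3
Reactants: 3 methyl 2,4-dihydroxy-3,5,6-trimethylbenzoate
Product: 4 methyl 2,4-dimethoxy-3,5,6-trimethylbenzoate
Conditions: Me2SO4 (3 equiv), K2CO3 (4 equiv), acetone, reflux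
Reagents that add atoms: dimethyl sulfate, COS(=O)(=O)OC
Why: Williamson O-methylation of both phenols with a hard electrophile in a non-protic medium, conditions under which resorcylic esters are etherified at oxygen and not at carbon; the ethers mask the acidic OH groups for the carbanion chemistry of step 4.

Step 4
Reactants: 4 methyl 2,4-dimethoxy-3,5,6-trimethylbenzoate; 5 N-methoxy-N-methylacetamide
Product: 6 methyl 2,4-dimethoxy-3,5-dimethyl-6-(2-oxopropyl)benzoate
Conditions: LiN(iPr)2 (1.2 equiv), THF, −78 °C; then 5 (1.5 equiv), −78 to −40 °C; sat. aq. NH4Cl
Reagents that add atoms: none
Why: Lateral (benzylic) lithiation of an ortho-toluate followed by acylation with an N-methoxy-N-methylamide; only the C6 methyl group is conjugated with the ester and is deprotonated, and the chelated tetrahedral adduct withholds the ketone until the quench, so a second addition should not occur.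

Step 5
Reactants: 6 methyl 2,4-dimethoxy-3,5-dimethyl-6-(2-oxopropyl)benzoate
Product: 8 6,8-dihydroxy-3,5,7-trimethyl-1H-isochromen-1-one, via 6,8-dimethoxy-3,5,7-trimethyl-1H-isochromen-1-one 7 (not isolated)
Conditions: p-TsOH·H2O (0.2 equiv), toluene, 110 °C, MeOH distilled off; evaporate; then BBr3 (4 equiv), CH2Cl2, −78 °C to rt; H2O, 0 °C
Reagents that add atoms: none
Why: Acid-catalyzed enol lactonization (6-exo-trig attack of the ketone enol oxygen on the ester, driven by loss of MeOH and by formation of the conjugated 2-benzopyranone), then BBr3 cleavage of both aryl methyl ethers, a standard operation on methoxyisocoumarins that leaves the enol lactone intact; the 8-OMe is assisted by chelation to C1=O and the 6-OMe by its twist out of the ring plane between two methyl groups.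

Step 6
Reactants: 9 (2E,6E)-farnesol
Product: 10 tert-butyl (2E,6E)-3,7,11-trimethyldodeca-2,6,10-trien-1-yl carbonate
Conditions: Boc2O (1.3 equiv), Bu4NHSO4 (5 mol %), 30% aq. NaOH, CH2Cl2, 0 °C to rt
Reagents that add atoms: di-tert-butyl dicarbonate, CC(C)(C)OC(=O)OC(=O)OC(C)(C)C
Why: Phase-transfer O-acylation of a primary allylic alcohol; the alkenes are inert, and the carbonate is the leaving group that later supplies both the π-allyl cation and its own base.

Step 7
Reactants: 8 6,8-dihydroxy-3,5,7-trimethyl-1H-isochromen-1-one; 10 tert-butyl (2E,6E)-3,7,11-trimethyldodeca-2,6,10-trien-1-yl carbonate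
Product: 11 (5S)-8-hydroxy-3,5,7-trimethyl-5-[(2E,6E)-3,7,11-trimethyldodeca-2,6,10-trien-1-yl]-1H-isochromene-1,6(5H)-dione
Conditions: Pd2(dba)3·CHCl3 (2.5 mol %), (R,R)-N,N′-(cyclohexane-1,2-diyl)bis[2-(diphenylphosphino)benzamide] (7.5 mol %), Cs2CO3 (2.0 equiv), 8 (1.3 equiv), 10 (1.0 equiv), degassed 1,4-dioxane, 15 °C; then cold 0.2 M aq. HCl
Reagents that add atoms: none
Why: Palladium-catalyzed asymmetric allylic alkylation (Tsuji–Trost reaction) run as a dearomatization: zerovalent palladium ionizes carbonate 10 with loss of CO2 and tert-butoxide to a cationic η3-farnesyl complex, and the cesium 6-oxide of 8 attacks its unsubstituted CH2 terminus through C5 on the face opposite the metal. The closest known reaction types are the intermolecular asymmetric allylic dearomatization of 1,3-disubstituted 2-naphthols with this ligand family and the linear, enantioselective prenylation of prochiral carbon nucleophiles through the same 1,1-disubstituted π-allyl complexes; 8 maps onto the naphthol with ring A as the benzo ring and C5 as C1, while the farnesyl electrophile and the heterocyclic ring are the extrapolations. No ring is closed; ring B is dearomatized and ring A is left intact. The new stereocenter C5 lies on the nucleophile, so it is controlled only by the chiral pocket of the ligand, which must distinguish the two faces of the flat bicyclic phenoxide (see the assumption on the ligand antipode). Site selectivity for C5 over C7 rests on the product side: C5 attack keeps the pyranone conjugation of ring A and the O8–H···O=C1 chelate, whereas C7 attack forces C4a=C5 and C8=C8a exocyclic to ring A; O6-farnesylation should be reversible under zerovalent palladium because the 6-oxide is a good nucleofuge, so any ether drains to the C5 product. Linear selectivity follows from forming a quaternary center at the less hindered allyl terminus, and the 2′E geometry should hold because syn/anti exchange would require a σ-complex at the tertiary carbon C3′. Over-alkylation at C7 of the product is held back by using 8 in excess with enough Cs2CO3 to keep both 8 and 11 deprotonated, so that the more basic and more nucleophilic phenoxide of 8, not the stabilized enolate of 11, meets the π-allyl complex.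

## Compound list

1 | methyl 2,4-dihydroxy-3,6-dimethylbenzoate | COC(=O)c1c(C)cc(O)c(C)c1O | starting material
2 | methyl 5-formyl-2,4-dihydroxy-3,6-dimethylbenzoate | COC(=O)c1c(C)c(C=O)c(O)c(C)c1O | intermediate
3 | methyl 2,4-dihydroxy-3,5,6-trimethylbenzoate | COC(=O)c1c(C)c(C)c(O)c(C)c1O | intermediate
4 | methyl 2,4-dimethoxy-3,5,6-trimethylbenzoate | COC(=O)c1c(C)c(C)c(OC)c(C)c1OC | intermediate
5 | N-methoxy-N-methylacetamide | CC(=O)N(C)OC | starting material
6 | methyl 2,4-dimethoxy-3,5-dimethyl-6-(2-oxopropyl)benzoate | COC(=O)c1c(CC(C)=O)c(C)c(OC)c(C)c1OC | intermediate
7 | 6,8-dimethoxy-3,5,7-trimethyl-1H-isochromen-1-one | Cc1cc2c(C)c(OC)c(C)c(OC)c2c(=O)o1 | intermediate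
8 | 6,8-dihydroxy-3,5,7-trimethyl-1H-isochromen-1-one | Cc1cc2c(C)c(O)c(C)c(O)c2c(=O)o1 | intermediate
9 | (2E,6E)-farnesol | CC(C)=CCC/C(C)=C/CC/C(C)=C/CO | starting material
10 | tert-butyl (2E,6E)-3,7,11-trimethyldodeca-2,6,10-trien-1-yl carbonate | CC(C)=CCC/C(C)=C/CC/C(C)=C/COC(=O)OC(C)(C)C | intermediate
11 | (5S)-8-hydroxy-3,5,7-trimethyl-5-[(2E,6E)-3,7,11-trimethyldodeca-2,6,10-trien-1-yl]-1H-isochromene-1,6(5H)-dione | CC(C)=CCC/C(C)=C/CC/C(C)=C/C[C@]1(C)C(=O)C(C)=C(O)c2c1cc(C)oc2=O | target

## Step count and least certain steps

Total step count: 7. Longest linear sequence: 6 steps (steps 1–5 and 7); step 6 is a one-step side branch.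

**Step 7 (key step).** Three things may go wrong:
- Insufficient site control: attack at C7 or a second allylation of the product enolate, because a pyranone is a weaker aromatic bias than a benzo ring.
- Poor enantiofacial discrimination, because the extra chelated O8–H and the lactone change the shape and ion pairing of the nucleophile relative to a naphthoxide.
- Partial loss of the 2′E geometry if capture of the π-allyl complex is slow.

Fallback, setting out from 8 and returning at 11: the dilithium salt of 8 (LiN(SiMe3)2, THF, −78 °C) is alkylated by SN2 displacement with (2E,6E)-farnesyl bromide, the known mode of dearomative prenylation of orsellinate-type arenes, which cannot scramble the alkene. This should give racemic 8-hydroxy-3,5,7-trimethyl-5-farnesyl-1H-isochromene-1,6(5H)-dione F1. F1 is then resolved by preparative supercritical-fluid chromatography on a polysaccharide chiral stationary phase, or as a salt of this vinylogous acid with a chiral amine, to give 11.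

**Step 4.** The benzylic anion may be quenched by proton transfer from the enolizable amide 5, may condense with the ester of unreacted 4, or may be slowed by the flanking C5 methyl group. Fallback, setting out from 4 and returning at 6: the same anion is trapped with CO2, an unhindered, non-enolizable electrophile, to give 2-[3,5-dimethoxy-2-(methoxycarbonyl)-4,6-dimethylphenyl]acetic acid F2. F2 is converted into the methyl ketone 6 by Dakin–West-type decarboxylative acetylation (Ac2O, 1-methylimidazole, heat), the classical arylacetic acid to arylacetone conversion.

**Step 5.** Enol lactonization of the hindered, electron-rich ester may be sluggish and allow aldol self-condensation of the ketone, and ether cleavage at the flanked 6-position may be incomplete. Fallback, setting out from 6 and returning at 7: the methyl ester is cleaved by SN2 attack at its methyl group (LiI, pyridine, reflux) to give 2,4-dimethoxy-3,5-dimethyl-6-(2-oxopropyl)benzoic acid F3. F3 is closed through its mixed anhydride ((CF3CO)2O, CH2Cl2), the standard keto-acid route to isocoumarins, to give 7, which is demethylated as in step 5.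

**Step 1.** Substitution at the flanked C5–H of the ester-deactivated ring may be slow and may be accompanied by titanium-assisted ester cleavage or O-formylation. Fallback, setting out from 1 and returning at 4 (bypassing 2 and 3): bromination at the same, only free position (NBS, MeCN, 0 °C) gives methyl 5-bromo-2,4-dihydroxy-3,6-dimethylbenzoate F4. O-methylation as in step 3 gives methyl 5-bromo-2,4-dimethoxy-3,6-dimethylbenzoate F5. Suzuki–Miyaura methylation (trimethylboroxine, Pd(OAc)2, SPhos, K3PO4, dioxane/H2O, 100 °C) then gives 4.

## Further compounds

F1 | step 7 | racemic 8-hydroxy-3,5,7-trimethyl-5-[(2E,6E)-3,7,11-trimethyldodeca-2,6,10-trien-1-yl]-1H-isochromene-1,6(5H)-dione | CC(C)=CCC/C(C)=C/CC/C(C)=C/CC1(C)C(=O)C(C)=C(O)c2c1cc(C)oc2=O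
F2 | step 4 | 2-[3,5-dimethoxy-2-(methoxycarbonyl)-4,6-dimethylphenyl]acetic acid | COC(=O)c1c(CC(O)=O)c(C)c(OC)c(C)c1OC
F3 | step 5 | 2,4-dimethoxy-3,5-dimethyl-6-(2-oxopropyl)benzoic acid | OC(=O)c1c(CC(C)=O)c(C)c(OC)c(C)c1OC
F4 | step 1 | methyl 5-bromo-2,4-dihydroxy-3,6-dimethylbenzoate | COC(=O)c1c(C)c(Br)c(O)c(C)c1O
F5 | step 1 | methyl 5-bromo-2,4-dimethoxy-3,6-dimethylbenzoate | COC(=O)c1c(C)c(Br)c(OC)c(C)c1OC
A1 | alternative 1 | racemic 8-hydroxy-3,5,7-trimethyl-5-[(2E,6E)-3,7,11-trimethyldodeca-2,6,10-trien-1-yl]-1H-isochromene-1,6(5H)-dione | CC(C)=CCC/C(C)=C/CC/C(C)=C/CC1(C)C(=O)C(C)=C(O)c2c1cc(C)oc2=O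
A2 | alternative 2 | 6-hydroxy-3,5,7-trimethyl-8-{[(2E,6E)-3,7,11-trimethyldodeca-2,6,10-trien-1-yl]oxy}-1H-isochromen-1-one | Cc1cc2c(C)c(O)c(C)c(OC/C=C(C)/CC/C=C(C)/CCC=C(C)C)c2c(=O)o1
A3 | alternative 2 | 6-hydroxy-3,5,7-trimethyl-7-[(6E)-3,7,11-trimethyldodeca-1,6,10-trien-3-yl]-1H-isochromene-1,8(7H)-dione | CC1=CC2=C(C(=O)O1)C(=O)C(C)(C(C)(C=C)CC/C=C(C)/CCC=C(C)C)C(O)=C2C
A4 | alternative 3 | methyl 2,4-dihydroxy-3,5-dimethylbenzoate | COC(=O)c1cc(C)c(O)c(C)c1O
A5 | alternative 3 | (3S)-6-hydroxy-3,5-dimethyl-4-oxo-3-[(2E,6E)-3,7,11-trimethyldodeca-2,6,10-trien-1-yl]cyclohexa-1,5-diene-1-carboxylic acid | CC(C)=CCC/C(C)=C/CC/C(C)=C/C[C@]1(C)C(=O)C(C)=C(O)C(C(O)=O)=C1
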